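**Strategy.** The chain is numbered C1 (benzylic CH2 on ring A, the 4-hydroxy-3-methoxyphenyl ring) to C7 (benzylic CH2 on ring B, the 3,4-dihydroxy-5-methoxyphenyl ring). Everything rests on cutting the C7–ring B bond. The fragment C5(=O)–C6–C7–ring B is a β-aryl ketone, which a cyclopropanol (C5 carbinol, C6 and C7 ring methylenes) delivers when palladium opens it and joins it to a ring B bromide: one operation makes the C7–aryl bond and unveils the C5 ketone. The precursor is a 1-alkylcyclopropanol carrying the (R)-configured, silyl-protected C3 carbinol and benzyl-protected ring A, reached by Noyori reduction of a β-keto ester and Kulinkovich cyclopropanation.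

Key step: step 8

**Remarks on the chemistry**
- Configuration: the only stereocentre (C3 of the chain, locant 5 in the heptan-3-one name) is R in the target. It keeps the descriptor R in 6, 7, 8, 13 and 14, because the oxygenated branch (ester, cyclopropanol or ketone carbon) always outranks the arylethyl branch.
- Assumption: alcohol 1 is purchased; otherwise NaBH4 reduction of 4-(benzyloxy)-3-methoxybenzaldehyde supplies it in one extra step.
- Protecting groups: benzyl on all three phenols (one hydrogenolysis at the end) and TBS on the C3 oxygen. TBS goes on and off under near-neutral conditions, so the aldol-type unit never meets strong acid or base.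

**Route**

Step 1
Reactants: 1 [4-(benzyloxy)-3-methoxyphenyl]methanol
Product: 2 1-(benzyloxy)-4-(bromomethyl)-2-methoxybenzene (4-benzyloxy-3-methoxybenzyl bromide)
Conditions: PBr3 (0.4 equiv), Et2O, 0 °C; used crude at once
Reagents that add atoms: phosphorus tribromide BrP(Br)Br
Why: Bromination of a primary benzylic alcohol through its phosphite ester (SN2 displacement by bromide) is fast at 0 °C and leaves the aryl benzyl and methyl ethers untouched.

Step 2
Reactants: 2 1-(benzyloxy)-4-(bromomethyl)-2-methoxybenzene, 3 methyl acetoacetate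
Product: 5 methyl 5-[4-(benzyloxy)-3-methoxyphenyl]-3-oxopentanoate, via acetoacetate dianion 4 (not isolated)
Conditions: 3 (1.3 equiv), NaH, THF, 0 °C; n-BuLi, 0 °C; then 2, 0 °C to rt; 1 M HCl
Reagents that add atoms: none
Why: Weiler dianion alkylation, in which the more basic terminal carbanion of the acetoacetate dianion attacks the reactive benzylic bromide and so forms the C1–C2 bond with the β-keto ester intact.

Step 3
Reactants: 5 methyl 5-[4-(benzyloxy)-3-methoxyphenyl]-3-oxopentanoate
Product: 6 methyl (3R)-5-[4-(benzyloxy)-3-methoxyphenyl]-3-hydroxypentanoate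
Conditions: H2 (50 atm), RuCl2[(R)-BINAP] (0.5 mol%), MeOH, 50 °C
Reagents that add atoms: none
Why: Noyori asymmetric hydrogenation, in which the chelated β-keto ester receives hydride on the carbonyl face dictated by the (R)-BINAP ligand, setting the carbinol as R (the same sense as methyl acetoacetate to methyl (R)-3-hydroxybutanoate), while ruthenium does not cleave the benzyl ether.

Step 4
Reactants: 6 methyl (3R)-5-[4-(benzyloxy)-3-methoxyphenyl]-3-hydroxypentanoate
Product: 7 methyl (3R)-5-[4-(benzyloxy)-3-methoxyphenyl]-3-[(tert-butyldimethylsilyl)oxy]pentanoate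
Conditions: TBSCl (1.3 equiv), imidazole (2.5 equiv), DMF, rt
Reagents that add atoms: tert-butyldimethylsilyl chloride CC(C)(C)[Si](C)(C)Cl
Why: Imidazole-promoted silylation of an unhindered secondary alcohol (Corey protocol) is mild enough to avoid retro-aldol cleavage or dehydration of the β-hydroxy ester and does not touch the stereocentre.

Step 5
Reactants: 7 methyl (3R)-5-[4-(benzyloxy)-3-methoxyphenyl]-3-[(tert-butyldimethylsilyl)oxy]pentanoate
Product: 8 1-[(2R)-4-[4-(benzyloxy)-3-methoxyphenyl]-2-[(tert-butyldimethylsilyl)oxy]butyl]cyclopropan-1-ol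
Conditions: EtMgBr (3 equiv, slow addition), Ti(OiPr)4 (0.3 equiv), THF, 0 °C to rt; aq. NH4Cl
Reagents that add atoms: ethylmagnesium bromide CC[Mg]Br
Why: Kulinkovich cyclopropanation, in which the titanacyclopropane formed from EtMgBr and Ti(OiPr)4 acts as a 1,2-dicarbanion on the ester carbonyl and turns it into the cyclopropanol (C5 carbinol, C6 and C7 ring methylenes) without disturbing the silyl ether, the benzyl ether or the stereocentre.

Step 6
Reactants: 9 5-bromo-2-hydroxy-3-methoxybenzaldehyde
Product: 11 5-bromo-3-methoxybenzene-1,2-diol, via aryl formate 10 (not isolated)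
Conditions: 30% aq. H2O2 (1.2 equiv), NaOH (1.1 equiv), H2O/THF, 0 °C to rt, N2; then 1 M HCl
Reagents that add atoms: hydrogen peroxide OO
Why: Dakin oxidation, in which hydroperoxide adds to the ortho-hydroxy aldehyde, the aryl group migrates to oxygen and the formate is saponified in the flask, placing the second phenol exactly where the formyl carbon was.

Step 7
Reactants: 11 5-bromo-3-methoxybenzene-1,2-diol
Product: 12 1,2-bis(benzyloxy)-5-bromo-3-methoxybenzene
Conditions: BnBr (2.4 equiv), K2CO3 (3 equiv), DMF, 60 °C, N2
Reagents that add atoms: benzyl bromide BrCc1ccccc1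
Why: Williamson etherification of both phenols with a reactive benzylic halide under carbonate is reliable and masks the oxidation-prone catechol before the palladium step.

Step 8
Reactants: 8 1-[(2R)-4-[4-(benzyloxy)-3-methoxyphenyl]-2-[(tert-butyldimethylsilyl)oxy]butyl]cyclopropan-1-ol, 12 1,2-bis(benzyloxy)-5-bromo-3-methoxybenzene
Product: 13 (5R)-1-[3,4-bis(benzyloxy)-5-methoxyphenyl]-7-[4-(benzyloxy)-3-methoxyphenyl]-5-[(tert-butyldimethylsilyl)oxy]heptan-3-one
Conditions: 8 (1.0 equiv), 12 (1.2 equiv), Pd(OAc)2 (5 mol%), XPhos (10 mol%), Cs2CO3 (1.5 equiv), toluene, 80 °C, Ar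
Reagents that add atoms: none
Why: Bromide 12 adds oxidatively to zerovalent palladium (formed in the flask from Pd(OAc)2 and XPhos), carbonate-assisted exchange with the O–H of 8 gives a divalent palladium cyclopropoxide, strain-driven β-carbon elimination opens the ring to the palladium homoenolate (Pd on C7, C5 now the ketone), and reductive elimination forges the C7–aryl bond. The closest known reaction type is the palladium-catalysed ring-opening cross-coupling of 1-substituted cyclopropanols with aryl bromides to give β-aryl ketones. No ring is closed (one is opened) and no stereocentre is created; the C3 centre is remote, silyl-protected and carried through unchanged. Regiochemistry is not an issue because C6 and C7 are equivalent ring methylenes. The selectivity needed is reductive elimination over β-hydride elimination at C6, and the bulky electron-rich biaryl phosphine secures it while also speeding oxidative addition to the electron-rich bromide. The weakly basic carbonate in an aprotic, non-polar medium should keep the β-silyloxy ketone from E1cB loss of silanol and from α-arylation.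

Step 9
Reactants: 13 (5R)-1-[3,4-bis(benzyloxy)-5-methoxyphenyl]-7-[4-(benzyloxy)-3-methoxyphenyl]-5-[(tert-butyldimethylsilyl)oxy]heptan-3-one
Product: 14 (5R)-1-[3,4-bis(benzyloxy)-5-methoxyphenyl]-7-[4-(benzyloxy)-3-methoxyphenyl]-5-hydroxyheptan-3-one
Conditions: HF·pyridine, pyridine, THF, 0 °C to rt
Reagents that add atoms: none
Why: Fluoride-driven Si–O cleavage with pyridine-buffered HF·pyridine is close to neutral, so the β-hydroxy ketone should be released without dehydration or retro-aldol cleavage and with the carbinol configuration untouched.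

Step 10
Reactants: 14 (5R)-1-[3,4-bis(benzyloxy)-5-methoxyphenyl]-7-[4-(benzyloxy)-3-methoxyphenyl]-5-hydroxyheptan-3-one
Product: 15 (5R)-1-(3,4-dihydroxy-5-methoxyphenyl)-5-hydroxy-7-(4-hydroxy-3-methoxyphenyl)heptan-3-one
Conditions: H2 (1 atm), 10% Pd/C, EtOAc/MeOH, rt; filtration under N2
Reagents that add atoms: none
Why: Catalytic hydrogenolysis removes the three aryl benzyl ethers at room temperature without reducing the dialkyl ketone or the non-benzylic secondary alcohol, and the air-sensitive catechol is obtained by filtration and evaporation only.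

**Compound list**

1 | [4-(benzyloxy)-3-methoxyphenyl]methanol | COc1cc(CO)ccc1OCc1ccccc1 | starting material
2 | 1-(benzyloxy)-4-(bromomethyl)-2-methoxybenzene | COc1cc(CBr)ccc1OCc1ccccc1 | intermediate
3 | methyl acetoacetate | COC(=O)CC(C)=O | starting material
4 | methyl acetoacetate dianion, sodium lithium dienolate | [Li+].[Na+].[O-]C(=C)C=C([O-])OC | intermediate
5 | methyl 5-[4-(benzyloxy)-3-methoxyphenyl]-3-oxopentanoate | COC(=O)CC(=O)CCc1ccc(OCc2ccccc2)c(OC)c1 | intermediate
6 | methyl (3R)-5-[4-(benzyloxy)-3-methoxyphenyl]-3-hydroxypentanoate | COC(=O)C[C@H](O)CCc1ccc(OCc2ccccc2)c(OC)c1 | intermediate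
7 | methyl (3R)-5-[4-(benzyloxy)-3-methoxyphenyl]-3-[(tert-butyldimethylsilyl)oxy]pentanoate | COC(=O)C[C@H](O[Si](C)(C)C(C)(C)C)CCc1ccc(OCc2ccccc2)c(OC)c1 | intermediate
8 | 1-[(2R)-4-[4-(benzyloxy)-3-methoxyphenyl]-2-[(tert-butyldimethylsilyl)oxy]butyl]cyclopropan-1-ol | COc1cc(CC[C@@H](O[Si](C)(C)C(C)(C)C)CC2(O)CC2)ccc1OCc1ccccc1 | intermediate
9 | 5-bromo-2-hydroxy-3-methoxybenzaldehyde | COc1cc(Br)cc(C=O)c1O | starting material
10 | 5-bromo-2-hydroxy-3-methoxyphenyl formate | COc1cc(Br)cc(OC=O)c1O | intermediate
11 | 5-bromo-3-methoxybenzene-1,2-diol | COc1cc(Br)cc(O)c1O | intermediate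
12 | 1,2-bis(benzyloxy)-5-bromo-3-methoxybenzene | COc1cc(Br)cc(OCc2ccccc2)c1OCc1ccccc1 | intermediate
13 | (5R)-1-[3,4-bis(benzyloxy)-5-methoxyphenyl]-7-[4-(benzyloxy)-3-methoxyphenyl]-5-[(tert-butyldimethylsilyl)oxy]heptan-3-one | COc1cc(CC[C@@H](O[Si](C)(C)C(C)(C)C)CC(=O)CCc2cc(OCc3ccccc3)c(OCc3ccccc3)c(OC)c2)ccc1OCc1ccccc1 | intermediate
14 | (5R)-1-[3,4-bis(benzyloxy)-5-methoxyphenyl]-7-[4-(benzyloxy)-3-methoxyphenyl]-5-hydroxyheptan-3-one | COc1cc(CC[C@@H](O)CC(=O)CCc2cc(OCc3ccccc3)c(OCc3ccccc3)c(OC)c2)ccc1OCc1ccccc1 | intermediate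
15 | (5R)-1-(3,4-dihydroxy-5-methoxyphenyl)-5-hydroxy-7-(4-hydroxy-3-methoxyphenyl)heptan-3-one | COc1cc(CC[C@@H](O)CC(=O)CCc2cc(O)c(O)c(OC)c2)ccc1O | target

**Step count**

Total: 10 steps. Longest linear sequence: 8 steps (steps 1–5, then 8–10); the ring B bromide takes 2 steps (6–7).

**Steps most likely to fail**

1. Step 8. β-Hydride elimination from the palladium homoenolate may outrun reductive elimination, oxidative addition to the electron-rich bromide may be slow, or the base may cause loss of the silyloxy group from the product. The fallback sets out from 8 and returns at 13, and it turns the unwanted elimination into the intended path. Oxidative ring opening of 8 (Pd(OAc)2 cat., pyridine, O2, toluene, 80 °C) should give the vinyl ketone (5R)-7-[4-(benzyloxy)-3-methoxyphenyl]-5-[(tert-butyldimethylsilyl)oxy]hept-1-en-3-one F1. Heck coupling of this with bromide 12 (Pd(OAc)2, P(o-tol)3, Et3N, MeCN, 80 °C) should give the aryl enone (1E,5R)-1-[3,4-bis(benzyloxy)-5-methoxyphenyl]-7-[4-(benzyloxy)-3-methoxyphenyl]-5-[(tert-butyldimethylsilyl)oxy]hept-1-en-3-one F2. Conjugate reduction with [(Ph3P)CuH]6 in wet toluene, which spares benzyl and silyl ethers, then gives 13.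

2. Step 5. The Grignard reagent may act as a base and expel the β-silyloxy group, ethyl may add directly to the ester in competition with the titanium cycle, or the silyl group may migrate to the new cyclopropoxide. The fallback sets out from 7 and returns at 8 in one flask, using a non-basic carbenoid instead of a titanacycle. Samarium metal and CH2I2 in THF at 50 °C should iodomethylate the ester to (4R)-6-[4-(benzyloxy)-3-methoxyphenyl]-4-[(tert-butyldimethylsilyl)oxy]-1-iodohexan-2-one F3, which is not isolated. It is reduced in place to its samarium enolate, and Simmons–Smith-type methylenation of that enolate gives 8.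

3. Step 6. The electron-rich bromocatechol may be over-oxidised in alkaline peroxide (quinone formation and ring degradation). The fallback sets out from 9 and returns at 12, and it never exposes a free catechol to oxidant. The phenol is benzylated first (BnBr, K2CO3, DMF) to 2-(benzyloxy)-5-bromo-3-methoxybenzaldehyde F4. Baeyer–Villiger oxidation with mCPBA in CH2Cl2 gives 2-(benzyloxy)-5-bromo-3-methoxyphenyl formate F5, which is not isolated but methanolysed (K2CO3, MeOH) to 2-(benzyloxy)-5-bromo-3-methoxyphenol F6. A second benzylation (BnBr, K2CO3, DMF) gives 12.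

**Further compounds**

F1 | step 8 | (5R)-7-[4-(benzyloxy)-3-methoxyphenyl]-5-[(tert-butyldimethylsilyl)oxy]hept-1-en-3-one | COc1cc(CC[C@@H](O[Si](C)(C)C(C)(C)C)CC(=O)C=C)ccc1OCc1ccccc1
F2 | step 8 | (1E,5R)-1-[3,4-bis(benzyloxy)-5-methoxyphenyl]-7-[4-(benzyloxy)-3-methoxyphenyl]-5-[(tert-butyldimethylsilyl)oxy]hept-1-en-3-one | COc1cc(CC[C@@H](O[Si](C)(C)C(C)(C)C)CC(=O)/C=C/c2cc(OCc3ccccc3)c(OCc3ccccc3)c(OC)c2)ccc1OCc1ccccc1
F3 | step 5 | (4R)-6-[4-(benzyloxy)-3-methoxyphenyl]-4-[(tert-butyldimethylsilyl)oxy]-1-iodohexan-2-one | COc1cc(CC[C@@H](O[Si](C)(C)C(C)(C)C)CC(=O)CI)ccc1OCc1ccccc1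
F4 | step 6 | 2-(benzyloxy)-5-bromo-3-methoxybenzaldehyde | COc1cc(Br)cc(C=O)c1OCc1ccccc1
F5 | step 6 | 2-(benzyloxy)-5-bromo-3-methoxyphenyl formate | COc1cc(Br)cc(OC=O)c1OCc1ccccc1
F6 | step 6 | 2-(benzyloxy)-5-bromo-3-methoxyphenol | COc1cc(Br)cc(O)c1OCc1ccccc1
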